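The trimethylcyclohexene is cut from the side chain at ring carbon C1 and traced back to a cyclopentene. Its neighbours C2 (sp2, one methyl) and C6 (sp3, two methyls) differ by a single methyl, so a 2-bromo-1,3-dimethylcyclohexenyl cation is symmetric and either end may accept that methyl. The key step makes this cation by electrocyclic opening of 6,6-dibromo-1,5-dimethylbicyclo[3.1.0]hexane, the dibromocarbene adduct of 1,2-dimethylcyclopentene, and quenches it with AlMe3: the five-membered ring grows by the carbene carbon, and the alkene position, the quaternary carbon and a vinyl bromide at C1 arise together. B-alkyl Suzuki coupling, palladium-catalysed asymmetric O-allylation (stereocentre) and ring-closing metathesis (chromene) finish the synthesis.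

Key step: step 2

Remark on stereocontrol: the enantiomer of the DACH-phenyl bisphosphine ligand is chosen to give the (S)-ether from the (E)-carbonate in step 10.

Step 1
Reactants: 1 1,2-dimethylcyclopent-1-ene
Product: 2 cis-6,6-dibromo-1,5-dimethylbicyclo[3.1.0]hexane (meso)
Conditions: CHBr3, KOtBu, pentane, −20 → 0 °C; cold aqueous wash, solution concentrated cold and used at once
Reagents that add atoms: bromoform BrC(Br)Br
Why: Dibromocarbene, formed from bromoform by α-elimination, adds to the electron-rich tetrasubstituted alkene in a stereospecific [2+1] cyclopropanation; the cis ring fusion is the only one possible, and the adduct is kept cold because it is poised for ring opening.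

Step 2
Reactants: 2 cis-6,6-dibromo-1,5-dimethylbicyclo[3.1.0]hexane
Product: 4 1-bromo-2,6,6-trimethylcyclohex-1-ene, via allylic dibromide 3 (not isolated)
Conditions: CH2Cl2, −20 → 20 °C (ring opening to 3); then AlMe3 (hexane solution, 1.5 equiv), CH2Cl2, −78 → −20 °C
Reagents that add atoms: trimethylaluminium C[Al](C)C
Why: On warming, the bromide cis to the five-membered ring ionises while the C1–C5 bond shared by the three- and five-membered rings breaks in a disrotatory two-electron electrocyclic opening, so the cyclopentane grows by the former carbene carbon into the 2-bromo-1,3-dimethylcyclohexenyl cation, which collapses with bromide to the tertiary allylic dibromide 3; AlMe3 then re-ionises 3 and the bromotrimethylaluminate counter-ion delivers methyl to an allyl terminus. The closest known reaction types are the dihalocyclopropane-to-haloallyl halide rearrangement of dibromocarbene adducts of cyclopentenes and the methylation of tertiary halides by trialkylaluminium reagents through ion pairs. No ring is closed by bond formation: the six-membered ring results from cleavage of the zero-atom bridge of the bicyclo[3.1.0]hexane, and no stereocentre is created (3 is racemic and its stereocentre is lost in the cation). The step needs capture of the cation by methyl in preference to proton loss, and methylation at the right allyl terminus; the second point is void because the cation has a mirror plane through C2 (bearing Br) and C5, so both termini give 4, and the first is favoured by the non-basic methyl donor held in the ion pair at low temperature. The vinylic C–Br bond does not ionise and stays as the handle on the ring carbon that must carry the side chain.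

Step 3
Reactants: 5 geranyl acetate [(2E)-3,7-dimethylocta-2,6-dien-1-yl acetate]
Product: 7 (2E,6E)-3,7-dimethyl-8-oxoocta-2,6-dien-1-yl acetate, via 8-hydroxygeranyl acetate 6 (not isolated)
Conditions: SeO2 (cat.), t-BuOOH, CH2Cl2, rt; then crude mixture with MnO2, CH2Cl2, rt
Reagents that add atoms: tert-butyl hydroperoxide CC(C)(C)OO (terminal oxidant); selenium dioxide O=[Se]=O (oxygen carrier)
Why: The Riley allylic oxidation (ene reaction, then [2,3]-sigmatropic shift of the allylseleninic acid) attacks the E-methyl of the terminal trisubstituted alkene selectively, and MnO2 converges the allylic alcohol/enal mixture on the (E)-enal without touching the acetate or the 2,3-alkene.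

Step 4
Reactants: 7 (2E,6E)-3,7-dimethyl-8-oxoocta-2,6-dien-1-yl acetate
Product: 8 (2E,6E)-3,7-dimethylnona-2,6,8-trien-1-yl acetate
Conditions: Ph3PCH3Br, NaN(SiMe3)2 (1.05 equiv each), THF, −78 → 0 °C
Reagents that add atoms: methyltriphenylphosphonium bromide C[P+](c1ccccc1)(c1ccccc1)c1ccccc1.[Br-]
Why: Wittig methylenation of the enal by the non-stabilised ylide at low temperature is much faster than attack on the acetate and gives the terminal 1,3-diene without changing the two E alkenes.

Step 5
Reactants: 8 (2E,6E)-3,7-dimethylnona-2,6,8-trien-1-yl acetate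
Product: 9 (2E,6E)-3,7-dimethylnona-2,6,8-trien-1-ol
Conditions: K2CO3 (cat.), MeOH, rt
Reagents that add atoms: none
Why: Base-catalysed transesterification removes the allylic acetate, which would otherwise ionise to a π-allyl complex with zerovalent palladium in the next step.

Step 6
Reactants: 9 (2E,6E)-3,7-dimethylnona-2,6,8-trien-1-ol; 4 1-bromo-2,6,6-trimethylcyclohex-1-ene
Product: 11 (2E,6E)-3,7-dimethyl-9-(2,6,6-trimethylcyclohex-1-en-1-yl)nona-2,6-dien-1-ol, via bis(9-BBN) alkylborane borinate 10 (not isolated)
Conditions: 9-BBN-H dimer (2.2 equiv B–H), THF, 0 °C → rt; aq. Cs2CO3 added first, then 4, Pd(dppf)Cl2·CH2Cl2 (5 mol %), Ph3As, DMF/THF/H2O, 50 °C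
Reagents that add atoms: none
Why: 9-BBN first converts the hydroxyl into its borinate (H2 evolved) and then hydroborates only the monosubstituted terminus of the diene with boron on the terminal carbon, the trisubstituted alkenes being far slower, and the B-alkyl Suzuki–Miyaura coupling (oxidative addition of zerovalent palladium into the vinylic C–Br bond, base-assisted transmetalation, reductive elimination) then forms the sp2–sp3 bond between ring carbon C1 and the chain without touching either E alkene.

Step 7
Reactants: 11 (2E,6E)-3,7-dimethyl-9-(2,6,6-trimethylcyclohex-1-en-1-yl)nona-2,6-dien-1-ol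
Product: 12 (2E,6E)-3,7-dimethyl-9-(2,6,6-trimethylcyclohex-1-en-1-yl)nona-2,6-dien-1-yl methyl carbonate
Conditions: ClCO2Me, pyridine, CH2Cl2, 0 °C
Reagents that add atoms: methyl chloroformate COC(=O)Cl
Why: Acylation of the primary allylic alcohol gives the methyl carbonate, the leaving group that ionises irreversibly (loss of CO2) and supplies its own base in the allylation.

Step 8
Reactants: 13 2,5-dihydroxybenzaldehyde
Product: 14 2-hydroxy-5-[(triisopropylsilyl)oxy]benzaldehyde
Conditions: i-Pr3SiCl (1.05 equiv), imidazole, CH2Cl2, 0 °C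
Reagents that add atoms: chlorotriisopropylsilane CC(C)[Si](Cl)(C(C)C)C(C)C
Why: Silyl ether formation is selective for the 5-hydroxyl because the 2-hydroxyl is held in a hydrogen bond to the aldehyde and is flanked by it.

Step 9
Reactants: 14 2-hydroxy-5-[(triisopropylsilyl)oxy]benzaldehyde
Product: 15 2-ethenyl-4-[(triisopropylsilyl)oxy]phenol
Conditions: Ph3PCH3Br, NaN(SiMe3)2 (2.4 equiv each, one equivalent consumed by the phenol), THF, 0 °C → rt; aq. NH4Cl; used promptly
Reagents that add atoms: methyltriphenylphosphonium bromide C[P+](c1ccccc1)(c1ccccc1)c1ccccc1.[Br-]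
Why: Wittig methylenation of the salicylaldehyde phenoxide gives the 2-vinylphenol, and the bulky triisopropylsilyl ether withstands the basic ylide.

Step 10
Reactants: 12 (2E,6E)-3,7-dimethyl-9-(2,6,6-trimethylcyclohex-1-en-1-yl)nona-2,6-dien-1-yl methyl carbonate; 15 2-ethenyl-4-[(triisopropylsilyl)oxy]phenol
Product: 16 1-{[(3S,6E)-3,7-dimethyl-9-(2,6,6-trimethylcyclohex-1-en-1-yl)nona-1,6-dien-3-yl]oxy}-2-ethenyl-4-[(triisopropylsilyl)oxy]benzene
Conditions: Pd2(dba)3·CHCl3 (1 mol %), DACH-phenyl ligand [N,N′-(trans-cyclohexane-1,2-diyl)bis(2-(diphenylphosphanyl)benzamide)] (3 mol %) of the enantiomeric series that gives the (S)-ether, CH2Cl2, rt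
Reagents that add atoms: none
Why: Tsuji–Trost asymmetric allylic O-alkylation, in which zerovalent palladium ionises the carbonate (CO2 and methoxide are released, the latter deprotonating the phenol) to a π-allyl complex of divalent palladium and the phenoxide attacks its more substituted terminus from the face left open by the chiral pocket of the ligand, which sets the quaternary C–O stereocentre as S while the E geometry of the carbonate fixes which allyl face the metal holds.

Step 11
Reactants: 16 1-{[(3S,6E)-3,7-dimethyl-9-(2,6,6-trimethylcyclohex-1-en-1-yl)nona-1,6-dien-3-yl]oxy}-2-ethenyl-4-[(triisopropylsilyl)oxy]benzene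
Product: 17 triisopropyl({(2S)-2-methyl-2-[(3E)-4-methyl-6-(2,6,6-trimethylcyclohex-1-en-1-yl)hex-3-en-1-yl]-2H-chromen-6-yl}oxy)silane
Conditions: second-generation Grubbs catalyst (H2IMes)(PCy3)Cl2Ru=CHPh (5 mol %), CH2Cl2 (dilute), 40 °C
Reagents that add atoms: none
Why: In this ring-closing metathesis the ruthenium carbene forms at the unhindered styrene vinyl group and closes onto the neighbouring tertiary allylic vinyl group to the six-membered 2H-chromene (ethylene lost) faster than it can engage the trisubstituted or tetrasubstituted alkenes, and the quaternary stereocentre cannot epimerise.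

Step 12
Reactants: 17 triisopropyl({(2S)-2-methyl-2-[(3E)-4-methyl-6-(2,6,6-trimethylcyclohex-1-en-1-yl)hex-3-en-1-yl]-2H-chromen-6-yl}oxy)silane
Product: 18 (2S)-2-methyl-2-[(3E)-4-methyl-6-(2,6,6-trimethylcyclohex-1-en-1-yl)hex-3-en-1-yl]-2H-chromen-6-ol
Conditions: Bu4NF, THF, 0 °C, under argon; aq. NH4Cl
Reagents that add atoms: none
Why: Fluoride-induced desilylation of the aryl silyl ether leaves the chromene, the three alkenes and the stereocentre untouched, and the air-sensitive hydroquinone monoether is freed only in the last step.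

Compound list
1 | 1,2-dimethylcyclopent-1-ene | CC1=C(C)CCC1 | starting material
2 | cis-6,6-dibromo-1,5-dimethylbicyclo[3.1.0]hexane (meso) | C[C@@]12CCC[C@]1(C)C2(Br)Br | intermediate
3 | 2,3-dibromo-1,3-dimethylcyclohex-1-ene (racemic, not isolated) | CC1=C(Br)C(C)(Br)CCC1 | intermediate
4 | 1-bromo-2,6,6-trimethylcyclohex-1-ene | CC1=C(Br)C(C)(C)CCC1 | intermediate
5 | geranyl acetate | CC(C)=CCC/C(C)=C/COC(C)=O | starting material
6 | (2E,6E)-8-hydroxy-3,7-dimethylocta-2,6-dien-1-yl acetate (not isolated) | OC/C(C)=C/CC/C(C)=C/COC(C)=O | intermediate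
7 | (2E,6E)-3,7-dimethyl-8-oxoocta-2,6-dien-1-yl acetate | O=C/C(C)=C/CC/C(C)=C/COC(C)=O | intermediate
8 | (2E,6E)-3,7-dimethylnona-2,6,8-trien-1-yl acetate | C=C/C(C)=C/CC/C(C)=C/COC(C)=O | intermediate
9 | (2E,6E)-3,7-dimethylnona-2,6,8-trien-1-ol | C=C/C(C)=C/CC/C(C)=C/CO | intermediate
10 | 9-[(3E,7E)-9-(9-borabicyclo[3.3.1]nonan-9-yloxy)-3,7-dimethylnona-3,7-dien-1-yl]-9-borabicyclo[3.3.1]nonane (not isolated) | B1(CC/C(C)=C/CC/C(C)=C/COB2C3CCCC2CCC3)C2CCCC1CCC2 | intermediate
11 | (2E,6E)-3,7-dimethyl-9-(2,6,6-trimethylcyclohex-1-en-1-yl)nona-2,6-dien-1-ol | CC1=C(CC/C(C)=C/CC/C(C)=C/CO)C(C)(C)CCC1 | intermediate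
12 | (2E,6E)-3,7-dimethyl-9-(2,6,6-trimethylcyclohex-1-en-1-yl)nona-2,6-dien-1-yl methyl carbonate | CC1=C(CC/C(C)=C/CC/C(C)=C/COC(=O)OC)C(C)(C)CCC1 | intermediate
13 | 2,5-dihydroxybenzaldehyde | O=Cc1cc(O)ccc1O | starting material
14 | 2-hydroxy-5-[(triisopropylsilyl)oxy]benzaldehyde | O=Cc1cc(O[Si](C(C)C)(C(C)C)C(C)C)ccc1O | intermediate
15 | 2-ethenyl-4-[(triisopropylsilyl)oxy]phenol | C=Cc1cc(O[Si](C(C)C)(C(C)C)C(C)C)ccc1O | intermediate
16 | 1-{[(3S,6E)-3,7-dimethyl-9-(2,6,6-trimethylcyclohex-1-en-1-yl)nona-1,6-dien-3-yl]oxy}-2-ethenyl-4-[(triisopropylsilyl)oxy]benzene | CC1=C(CC/C(C)=C/CC[C@@](C)(C=C)Oc2ccc(O[Si](C(C)C)(C(C)C)C(C)C)cc2C=C)C(C)(C)CCC1 | intermediate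
17 | triisopropyl({(2S)-2-methyl-2-[(3E)-4-methyl-6-(2,6,6-trimethylcyclohex-1-en-1-yl)hex-3-en-1-yl]-2H-chromen-6-yl}oxy)silane | CC1=C(CC/C(C)=C/CC[C@@]2(C)C=Cc3cc(O[Si](C(C)C)(C(C)C)C(C)C)ccc3O2)C(C)(C)CCC1 | intermediate
18 | (2S)-2-methyl-2-[(3E)-4-methyl-6-(2,6,6-trimethylcyclohex-1-en-1-yl)hex-3-en-1-yl]-2H-chromen-6-ol | CC1=C(CC/C(C)=C/CC[C@@]2(C)C=Cc3cc(O)ccc3O2)C(C)(C)CCC1 | target

Total step count: 12.
Longest linear sequence: 8 steps (steps 3, 4, 5, 6, 7, 10, 11, 12, from geranyl acetate). The ring fragment (steps 1, 2) joins at step 6 and the phenol fragment (steps 8, 9) at step 10.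

Steps most likely to fail

Step 2. Proton loss from the allyl cation, or loss of HBr from 3 before the aluminium reagent is added, may outrun methyl transfer and give bromodienes instead of the quaternary carbon. The fallback keeps the ring enlargement but changes the C–C bond formation from cation capture to organocopper allylic substitution. It sets out from 2: AgOAc in AcOH at rt should open the cyclopropane with capture by acetate to give 2-bromo-1,3-dimethylcyclohex-2-en-1-yl acetate F1. Me2CuLi in Et2O at −78 → 0 °C should then replace the allylic acetate by methyl; direct and allylically transposed attack give the same product because the allyl unit is symmetric. The fallback comes back to the route at 4.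

Step 6. Oxidative addition of zerovalent palladium into the hindered tetrasubstituted C–Br bond may be so slow that protodeboronation and β-hydride elimination of the alkylborane consume the chain partner. The fallback forms the neighbouring sp3–sp3 bond by sulfone alkylation instead. It sets out from 4 and from 6 (isolated after the SeO2 stage of step 3, before MnO2).
- Bromide 4 is exchanged with t-BuLi (THF, −78 °C) and the vinyllithium is trapped with paraformaldehyde to give (2,6,6-trimethylcyclohex-1-en-1-yl)methanol F2.
- PBr3 (Et2O, 0 °C) gives 2-(bromomethyl)-1,3,3-trimethylcyclohex-1-ene F3, and PhSO2Na in DMF gives {[(2,6,6-trimethylcyclohex-1-en-1-yl)methyl]sulfonyl}benzene F4.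
- Alcohol 6 with PBr3 (Et2O, −10 °C) gives (2E,6E)-8-bromo-3,7-dimethylocta-2,6-dien-1-yl acetate F5.
- The anion of F4 (n-BuLi, THF, −78 °C) is alkylated with F5 to give (2E,6E)-3,7-dimethyl-9-(phenylsulfonyl)-9-(2,6,6-trimethylcyclohex-1-en-1-yl)nona-2,6-dien-1-yl acetate F6.
- Pd(dppf)Cl2 with LiBHEt3 (THF, 0 °C) removes the allylic sulfonyl group reductively and cleaves the acetate.

The fallback comes back to the route at 11.

Step 10. π–σ–π equilibration of the allyl complex and attack of the hindered ortho-substituted phenoxide at the primary terminus may erode the enantiomeric purity and the branched selectivity. The fallback gives up catalyst control and separates enantiomers. It sets out from 11: MnO2 (CH2Cl2, rt) gives (2E,6E)-3,7-dimethyl-9-(2,6,6-trimethylcyclohex-1-en-1-yl)nona-2,6-dienal F7. Condensation with hydroquinone in pyridine at 110 °C (aldol-type condensation to the ortho-quinone methide, then oxa-6π electrocyclisation) gives racemic 2-methyl-2-[(3E)-4-methyl-6-(2,6,6-trimethylcyclohex-1-en-1-yl)hex-3-en-1-yl]-2H-chromen-6-ol F8 without any protecting group. Preparative chromatography on a chiral stationary phase then delivers the (S)-enantiomer. The fallback comes back to the route at 18 and bypasses 12 to 17.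

Further compounds
F1 | step 2 | 2-bromo-1,3-dimethylcyclohex-2-en-1-yl acetate (racemic) | CC1=C(Br)C(C)(OC(C)=O)CCC1
F2 | step 6 | (2,6,6-trimethylcyclohex-1-en-1-yl)methanol | CC1=C(CO)C(C)(C)CCC1
F3 | step 6 | 2-(bromomethyl)-1,3,3-trimethylcyclohex-1-ene | CC1=C(CBr)C(C)(C)CCC1
F4 | step 6 | {[(2,6,6-trimethylcyclohex-1-en-1-yl)methyl]sulfonyl}benzene | CC1=C(CS(=O)(=O)c2ccccc2)C(C)(C)CCC1
F5 | step 6 | (2E,6E)-8-bromo-3,7-dimethylocta-2,6-dien-1-yl acetate | BrC/C(C)=C/CC/C(C)=C/COC(C)=O
F6 | step 6 | (2E,6E)-3,7-dimethyl-9-(phenylsulfonyl)-9-(2,6,6-trimethylcyclohex-1-en-1-yl)nona-2,6-dien-1-yl acetate (racemic) | CC1=C(C(C/C(C)=C/CC/C(C)=C/COC(C)=O)S(=O)(=O)c2ccccc2)C(C)(C)CCC1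
F7 | step 10 | (2E,6E)-3,7-dimethyl-9-(2,6,6-trimethylcyclohex-1-en-1-yl)nona-2,6-dienal | CC1=C(CC/C(C)=C/CC/C(C)=C/C=O)C(C)(C)CCC1
F8 | step 10 | racemic 2-methyl-2-[(3E)-4-methyl-6-(2,6,6-trimethylcyclohex-1-en-1-yl)hex-3-en-1-yl]-2H-chromen-6-ol | CC1=C(CC/C(C)=C/CCC2(C)C=Cc3cc(O)ccc3O2)C(C)(C)CCC1
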